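(All runs are simulated with constants of no real substance; noise was put on by code.)

1. I decide to treat the west run as the north-east run on another clock: I ask how many north-east minutes one west minute is worth, and read the share turned off the north-east readings. Starting material is the limiting reagent in both. Partner stands to it at 2.00 in the north-east run and 1.94 in the west run, so partner falls by nearly the same fraction at equal shares turned.

| flask | starting material | partner | catalyst | time |
|---|---|---|---|---|
| north-east | 0.500 M | 1.00 M | 0.0150 M |  |
| north | 0.500 M | 3.00 M | 0.0150 M |  |
| south-west | 1.00 M | 1.00 M | 0.0150 M |  |
| west | 0.170 M | 0.330 M | 0.0150 M | 8.5 min |

| north-east run: time / min | north-east run: [target] / M | north run: time / min | north run: [target] / M | south-west run: time / min | south-west run: [target] / M |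
|---|---|---|---|---|---|
| 0.65 | 0.078 | 0.65 | 0.152 | 0.65 | 0.094 |
| 2.0 | 0.195 | 2.0 | 0.337 | 2.0 | 0.265 |
| 3.8 | 0.306 | 3.8 | 0.443 | 3.8 | 0.427 |
| 5.9 | 0.389 | 5.9 | 0.487 | 5.9 | 0.560 |
| 8.5 | 0.450 | 8.5 | 0.503 | 8.5 | 0.682 |

(readings scatter by 0.004 M)

* reaction order in [starting material] at the outset, round the charge of the north-east run, defined at two percent of the starting material turned into target (one fixed amount of target, the same in the runs compared)
* reaction order in [partner] at the outset, round the charge of the north-east run, defined at two percent of the starting material turned into target
* target in the west run at 8.5 min, as a share of the starting material charged

- Overall: starting material + partner -> target, with catalyst as catalyst.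
- Constant volume, constant temperature.
- What is held in complexes is read along with the free species.
- An order is taken over about fifteen percent of the charge, up and down.

2. Free extreme: suppose the catalyst is free of starting material. The share turned per minute then follows partner, the clock is 0.330, and the west run at 8.5 min matches the north-east run at 2.81 min, a share of 48.9 %.

3. Held extreme: suppose the catalyst sits wholly on starting material, its resting state. The rate then ignores the charge, the clock is 0.971, and the match is 8.25 min, a share of 88.8 %, higher.

4. The readings lie between these. At 2.0 min the share-rate, ln(charge/charge left) over time, is 0.247 min⁻¹ in the north-east run and 0.154 min⁻¹ in the south-west run, a ratio of 1.61, between 1 for the free extreme and 2.00 for the held one. That reads a holding charge of 0.326 M, the charge of starting material at which free and held catalyst are equal. The order in starting material is then the free share of catalyst, 0.395 at the north-east charge.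

5. My estimate of the clock is 0.550 at the start, and it drifts to 0.463 at a share turned of 0.5. These clocks give 68.1 % and 62.2 %, so I commit to 65.2 %.

6. For partner, the north run over the north-east run reads a chord order of 0.745. I take the middle between that and first order, 0.873.

7. The forecast differs from my reckoning: 0.33, 0.74 and 78 %, above my share, on the ground that “the catalyst is tied up by starting material”.

8. The flask gives 0.52, 0.84 and 68.9 %.

    catalyst + starting material ⇌ catalyst-substrate complex, settled at all times (1.440 M⁻¹)
    catalyst-substrate complex + partner → target + catalyst (42.06 M⁻¹ min⁻¹)
    starting material + partner ⇌ idle substrate-reagent adduct, settled at all times (0.9420 M⁻¹)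
    2 starting material ⇌ idle substrate dimer, settled at all times (1.600 M⁻¹)

The forecast's 78 % is what a power-law fit gives. My holding charge of 0.326 M gave 65.2 % for the west run, and it puts the south-west run at a share of 0.5 after 4.51 min, from the north-east 2.81 min, against a simulated 4.79 min; the early south-west readings went into that holding charge, so this is a use of it and no independent check. In the west run, the joining of starting material and partner to the idle substrate-reagent adduct and the joining of starting material to the idle substrate dimer hold the target down: from 68.9 % it rises to 75.3 % without the adduct and to 73.2 % without the dimer.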